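**Strategy.** Everything rests on the pyranone ring C (flavanone numbering). The hemiketal carbon C4 is bonded to ring A (C4a) and to the ring B oxygen O2', and O1 sits on C8a, ortho to C4. The target is traced to flavone 15 and this to aryl ester 13, in which the ring B phenol oxygen carries the ring A acyl group and C8a carries fluorine. In one operation base moves the acyl group from O2' to the acetyl carbon (C3–C4 bond), and the diketone enolate oxygen then displaces fluoride (O1–C8a bond), closing ring C. A final enantioselective conjugate reduction sets C2, and the 2'-OH closes the hemiketal.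

Key step: step 7

Remark: flavanone numbering is used throughout (O1, C2, C3, C4, C4a, C5–C8, C8a; ring B C1'–C6'); in it the target is the 2R,4R hemiketal. Compounds 1, 3, 7 and 11 are taken as commercial.

**Step 1**
Reactants: 1 3-fluoro-5-methoxyphenol
Product: 2 1-fluoro-3-methoxy-5-(methoxymethoxy)benzene
Conditions: MOMCl, iPr2NEt, CH2Cl2, 0 °C → rt
Reagents that add atoms: chloromethyl methyl ether, COCCl
Why: Williamson-type O-alkylation of the phenol installs the MOM group, which protects the OH and later serves as the directing group for ortho-metalation.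

**Step 2**
Reactants: 2 1-fluoro-3-methoxy-5-(methoxymethoxy)benzene; 3 prenyl bromide (1-bromo-3-methylbut-2-ene)
Product: 5 1-fluoro-5-methoxy-3-(methoxymethoxy)-2-(3-methylbut-2-en-1-yl)benzene, via aryllithium 4 (not isolated)
Conditions: n-BuLi, THF, −78 °C; then 3, CuBr·SMe2 (10 mol %), −78 → −20 °C
Reagents that add atoms: none
Why: Directed ortho-metalation should remove the ring hydrogen flanked by fluorine (the strongest acidifier) and the chelating OMOM group in preference to the two positions next to OMe, and the aryllithium is allylated at the primary carbon of prenyl bromide before it can lose LiF.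

**Step 3**
Reactants: 5 1-fluoro-5-methoxy-3-(methoxymethoxy)-2-(3-methylbut-2-en-1-yl)benzene
Product: 6 3-fluoro-5-methoxy-2-(3-methylbut-2-en-1-yl)phenol
Conditions: 3 M HCl, MeOH, rt to 40 °C
Reagents that add atoms: none
Why: Acid-catalysed acetal exchange with methanol removes the MOM group under conditions mild enough that the ortho-prenylphenol should not cyclise to a chroman.

**Step 4**
Reactants: 6 3-fluoro-5-methoxy-2-(3-methylbut-2-en-1-yl)phenol; 7 prenal (3-methylbut-2-enal)
Product: 8 7-fluoro-5-methoxy-2,2-dimethyl-8-(3-methylbut-2-en-1-yl)-2H-chromene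
Conditions: PhB(OH)2, AcOH, toluene, reflux with azeotropic removal of water
Reagents that add atoms: none
Why: Chromene annulation of a phenol with an enal: boronate-templated hydroxyalkylation at the only free ortho carbon gives a benzodioxaborin that fragments to an ortho-quinone methide, whose oxa-6π electrocyclisation forms the 2,2-dimethyl-2H-chromene with the regiochemistry fixed by the prenyl group that blocks the other ortho carbon.

**Step 5**
Reactants: 8 7-fluoro-5-methoxy-2,2-dimethyl-8-(3-methylbut-2-en-1-yl)-2H-chromene
Product: 10 7-fluoro-5-methoxy-2,2-dimethyl-8-(3-methylbut-2-en-1-yl)-2H-chromene-6-carboxylic acid, via aryllithium 9 (not isolated)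
Conditions: n-BuLi, THF, −78 °C; CO2, −78 °C → rt; 1 M HCl
Reagents that add atoms: carbon dioxide, O=C=O
Why: Directed ortho-metalation at the single remaining ring hydrogen, which lies between fluorine and OMe, followed by carboxylation at −78 °C, where neither loss of LiF nor lateral metalation of the prenyl CH2 should compete.

**Step 6**
Reactants: 10 7-fluoro-5-methoxy-2,2-dimethyl-8-(3-methylbut-2-en-1-yl)-2H-chromene-6-carboxylic acid; 11 2',6'-dihydroxyacetophenone
Product: 13 2-acetyl-3-hydroxyphenyl 7-fluoro-5-methoxy-2,2-dimethyl-8-(3-methylbut-2-en-1-yl)-2H-chromene-6-carboxylate, via acid chloride 12 (not isolated)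
Conditions: (COCl)2, DMF (cat.), CH2Cl2, 0 °C → rt, evaporate; then 11 (2 equiv), Et3N, DMAP (cat.), CH2Cl2, 0 °C → rt
Reagents that add atoms: none
Why: Acyl chloride formation and DMAP-catalysed O-acylation of one phenol of the symmetric diol 11, held at the monoester by the excess of 11 and by the hydrogen bond of the second OH to the acetyl carbonyl.

**Step 7**
Reactants: 13 2-acetyl-3-hydroxyphenyl 7-fluoro-5-methoxy-2,2-dimethyl-8-(3-methylbut-2-en-1-yl)-2H-chromene-6-carboxylate
Product: 15 2-(2,6-dihydroxyphenyl)-5-methoxy-8,8-dimethyl-10-(3-methylbut-2-en-1-yl)-4H,8H-pyrano[3,2-g]chromen-4-one, via 1,3-diketone 14 (not isolated)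
Conditions: KN(SiMe3)2 (3.0 equiv), THF, −78 °C → rt; then DMF, 80 °C; 1 M HCl work-up
Reagents that add atoms: none
Why: KN(SiMe3)2 forms the ring B phenoxide and the acetyl enolate, whose carbon C3 adds 6-exo-trig to the ester carbonyl C4; the cyclic hemiketal alkoxide (it already has the C4 substitution pattern of the target) opens by loss of the O2' phenoxide, which completes a Baker–Venkataraman O→C acyl transfer and gives diketone 14 as its enolate. On heating in DMF the enolate oxygen on C2 attacks C8a, ortho to the C4 carbonyl, and fluoride leaves: an intramolecular SNAr that closes the six-membered ring C, equally an oxa-6π closure of the O1=C2–C3=C4–C4a=C8a array followed by loss of fluoride. The closest known reactions are the Baker–Venkataraman rearrangement of 2-aroyloxyacetophenones and the base-mediated cyclisation of 1-(2-fluoroaryl)-1,3-diketones to chromones. No stereocentre is formed, since 15 is planar; C2 is set in step 8. The step needs chemoselectivity for O1→C8a closure over dehydrative closure of the ring B phenol onto C4, and regioselectivity for C8a over C5; the first is secured by the fluoride leaving group and the water-free basic medium in which the hemiketal does not dehydrate, the second because only C8a carries a leaving group better than methoxide. The three equivalents of base are fully consumed, so no free strong base remains to isomerise the prenyl group.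

**Step 8**
Reactants: 15 2-(2,6-dihydroxyphenyl)-5-methoxy-8,8-dimethyl-10-(3-methylbut-2-en-1-yl)-4H,8H-pyrano[3,2-g]chromen-4-one
Product: 18 target hemiketal (2R,4R; O2' bonded to C4 which carries OH), via tris(silyl) enol ether 16 (not isolated), via (2R)-flavanone 17 (not isolated)
Conditions: Cu(OAc)2 (5 mol %), (R)-DTBM-SEGPHOS (5.5 mol %), (EtO)2MeSiH (6 equiv), toluene, 0 °C → rt; then 1 M HCl, THF, 0 °C
Reagents that add atoms: none
Why: Enantioselective CuH 1,4-reduction of the pyranone enone: the ligated copper hydride delivers hydride to one face of C2 (the ligand antipode is the one that gives 2R, to be confirmed on the first sample), the non-conjugated prenyl and chromene alkenes stay untouched, the phenols are silylated in passing and the enolate is held as its silyl enol ether, and after acidic desilylation the 2'-OH adds to the C4 ketone on the only face the bicyclo[3.3.1] frame allows, which fixes C4 as R.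

**Compound list**

1 | 3-fluoro-5-methoxyphenol | COc1cc(O)cc(F)c1 | starting material
2 | 1-fluoro-3-methoxy-5-(methoxymethoxy)benzene | COCOc1cc(F)cc(OC)c1 | intermediate
3 | prenyl bromide (1-bromo-3-methylbut-2-ene) | CC(C)=CCBr | starting material
4 | [2-fluoro-4-methoxy-6-(methoxymethoxy)phenyl]lithium | COCOc1cc(OC)cc(F)c1[Li] | intermediate
5 | 1-fluoro-5-methoxy-3-(methoxymethoxy)-2-(3-methylbut-2-en-1-yl)benzene | COCOc1cc(OC)cc(F)c1CC=C(C)C | intermediate
6 | 3-fluoro-5-methoxy-2-(3-methylbut-2-en-1-yl)phenol | COc1cc(O)c(CC=C(C)C)c(F)c1 | intermediate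
7 | prenal (3-methylbut-2-enal) | CC(C)=CC=O | starting material
8 | 7-fluoro-5-methoxy-2,2-dimethyl-8-(3-methylbut-2-en-1-yl)-2H-chromene | COc1cc(F)c(CC=C(C)C)c2OC(C)(C)C=Cc12 | intermediate
9 | [7-fluoro-5-methoxy-2,2-dimethyl-8-(3-methylbut-2-en-1-yl)-2H-chromen-6-yl]lithium | COc1c([Li])c(F)c(CC=C(C)C)c2OC(C)(C)C=Cc12 | intermediate
10 | 7-fluoro-5-methoxy-2,2-dimethyl-8-(3-methylbut-2-en-1-yl)-2H-chromene-6-carboxylic acid | COc1c(C(=O)O)c(F)c(CC=C(C)C)c2OC(C)(C)C=Cc12 | intermediate
11 | 2',6'-dihydroxyacetophenone (1-(2,6-dihydroxyphenyl)ethan-1-one) | CC(=O)c1c(O)cccc1O | starting material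
12 | 7-fluoro-5-methoxy-2,2-dimethyl-8-(3-methylbut-2-en-1-yl)-2H-chromene-6-carbonyl chloride | COc1c(C(=O)Cl)c(F)c(CC=C(C)C)c2OC(C)(C)C=Cc12 | intermediate
13 | 2-acetyl-3-hydroxyphenyl 7-fluoro-5-methoxy-2,2-dimethyl-8-(3-methylbut-2-en-1-yl)-2H-chromene-6-carboxylate | COc1c(C(=O)Oc3cccc(O)c3C(C)=O)c(F)c(CC=C(C)C)c2OC(C)(C)C=Cc12 | intermediate
14 | 1-(2,6-dihydroxyphenyl)-3-[7-fluoro-5-methoxy-2,2-dimethyl-8-(3-methylbut-2-en-1-yl)-2H-chromen-6-yl]propane-1,3-dione | COc1c(C(=O)CC(=O)c3c(O)cccc3O)c(F)c(CC=C(C)C)c2OC(C)(C)C=Cc12 | intermediate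
15 | 2-(2,6-dihydroxyphenyl)-5-methoxy-8,8-dimethyl-10-(3-methylbut-2-en-1-yl)-4H,8H-pyrano[3,2-g]chromen-4-one (flavone) | COc1c2C=CC(C)(C)Oc2c(CC=C(C)C)c2oc(-c3c(O)cccc3O)cc(=O)c12 | intermediate
16 | (2R)-2-{2,6-bis[diethoxy(methyl)silyloxy]phenyl}-4-[diethoxy(methyl)silyloxy]-5-methoxy-8,8-dimethyl-10-(3-methylbut-2-en-1-yl)-2H,8H-pyrano[3,2-g]chromene | COc1c2C=CC(C)(C)Oc2c(CC=C(C)C)c2O[C@@H](c3c(O[Si](C)(OCC)OCC)cccc3O[Si](C)(OCC)OCC)C=C(O[Si](C)(OCC)OCC)c12 | intermediate
17 | (2R)-2-(2,6-dihydroxyphenyl)-5-methoxy-8,8-dimethyl-10-(3-methylbut-2-en-1-yl)-2,3-dihydro-4H,8H-pyrano[3,2-g]chromen-4-one (open flavanone) | COc1c2C=CC(C)(C)Oc2c(CC=C(C)C)c2O[C@@H](c3c(O)cccc3O)CC(=O)c12 | intermediate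
18 | (2R,4R) cyclic hemiketal of 17, with O2' bonded to C4 and OH on C4 (CNP0170313.2) | COc1c2c(c(CC=C(C)C)c3c1[C@@]1(O)C[C@@H](O3)c3c(O)cccc3O1)OC(C)(C)C=C2 | target

**Step count and risks**

Total steps: 8. Longest linear sequence: 8 steps (1 → 18).

Step 8 is the most likely to fail. Hydride delivery to C2, which is flanked by two ortho-silyloxy groups, may be slow or poorly face-selective. Ring opening of the copper enolate by loss of the O1 aryloxide, followed by reclosure, may also erode the enantiomeric purity. The fallback sets out from flavone 15. LiBH(sec-Bu)3 in THF at −78 °C (in excess, since the phenols consume two equivalents), followed by NH4Cl work-up, should give the racemic hemiketal F1 by non-selective 1,4-reduction. Preparative chromatography on a chiral stationary phase (amylose tris(3,5-dimethylphenylcarbamate)) would then separate the enantiomers. The 2R,4R enantiomer is target 18, where the fallback comes back to the route.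

Step 7 is the second risk. The enolate may add too slowly to the ester carbonyl, which is shielded by its two ortho substituents, so that intermolecular ester cleavage takes over. The diketone may also close through the ring B phenol onto C4 instead of through O1 onto C8a. The fallback sets out from acid 10 (as its chloride 12) and ketone 11 and replaces the intramolecular acyl transfer by a crossed Claisen condensation on a protected ring B. Ketone 11 would be converted with MOMCl and iPr2NEt into 1-[2,6-bis(methoxymethoxy)phenyl]ethan-1-one F2. Its lithium enolate (LiN(SiMe3)2, 2.1 equiv, THF, −78 °C) would be C-acylated by 12 to the protected 1,3-diketone F3. K2CO3 in DMF at 80 °C would close ring C by displacement of fluoride to give the bis(methoxymethyl) flavone F4. 3 M HCl in MeOH would then remove both MOM groups and come back to the route at flavone 15.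

Step 2 is the third risk. Metalation may take place at the ring position between the two oxygen substituents instead of between fluorine and OMOM, or the ortho-fluoroaryllithium may lose LiF before it is allylated. The fallback sets out from phenol 1 and places the prenyl group by a sigmatropic shift instead of a metalation. Copper-catalysed O-alkylation with 3-chloro-3-methylbut-1-yne (CuCl2, DBU, MeCN, 0 °C) would give 1-fluoro-3-methoxy-5-[(2-methylbut-3-yn-2-yl)oxy]benzene F5. Semi-hydrogenation (H2, Pd/CaCO3 poisoned with Pb(OAc)2, quinoline, EtOAc) would give 1-fluoro-3-methoxy-5-[(2-methylbut-3-en-2-yl)oxy]benzene F6. Thermal Claisen rearrangement (xylene, 130 °C) should then move the allyl unit, with inversion to the prenyl form, to the ortho carbon between oxygen and fluorine, the site ortho to fluorine and para to OMe. This comes back to the route at phenol 6 and leaves out steps 1 to 3.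

**Further compounds**

F1 | step 8 | racemic hemiketal (racemate of 18) | COc1c2c(c(CC=C(C)C)c3c1C1(O)CC(O3)c3c(O)cccc3O1)OC(C)(C)C=C2
F2 | step 7 | 1-[2,6-bis(methoxymethoxy)phenyl]ethan-1-one | CC(=O)c1c(OCOC)cccc1OCOC
F3 | step 7 | 1-[2,6-bis(methoxymethoxy)phenyl]-3-[7-fluoro-5-methoxy-2,2-dimethyl-8-(3-methylbut-2-en-1-yl)-2H-chromen-6-yl]propane-1,3-dione | COCOc1cccc(OCOC)c1C(=O)CC(=O)c1c(OC)c2C=CC(C)(C)Oc2c(CC=C(C)C)c1F
F4 | step 7 | 2-[2,6-bis(methoxymethoxy)phenyl]-5-methoxy-8,8-dimethyl-10-(3-methylbut-2-en-1-yl)-4H,8H-pyrano[3,2-g]chromen-4-one | COCOc1cccc(OCOC)c1-c1cc(=O)c2c(OC)c3C=CC(C)(C)Oc3c(CC=C(C)C)c2o1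
F5 | step 2 | 1-fluoro-3-methoxy-5-[(2-methylbut-3-yn-2-yl)oxy]benzene | COc1cc(F)cc(OC(C)(C)C#C)c1
F6 | step 2 | 1-fluoro-3-methoxy-5-[(2-methylbut-3-en-2-yl)oxy]benzene | COc1cc(F)cc(OC(C)(C)C=C)c1
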